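The runs are calculated for substances that don't exist; scatter was added.

In a one-step world, pseudo-first-order in Z, the log drop ln([Z]start/[Z]) at a given time grows in step with charged G, and the order in G is one.

common to all: Z 0.20 M; L 0.20 M; D 29 mM (held)

|  | G | remark |
|---|---|---|
| Friday's | 0.40 mM | the very flask that is asked about, followed so far |
| Thursday's | 0.60 mM | run made earlier |
| flask | 0.40 mM |  |

Friday's run (percent of the Z and L together charged)

| time / s | J / % | Z / % |
|---|---|---|
| 15.0 | 3.6 | 47.1 |
| 40.0 | 8.9 | 40.8 |
| 80.0 | 17.4 | 35.2 |
| 120 | 18.1 | 30.6 |

Thursday's run (percent of the Z and L together charged)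

| time / min | J / % | Z / % |
|---|---|---|
| 0.250 | 3.5 | 48.0 |
| 0.667 | 12.3 | 36.9 |
| 1.50 | 21.9 | 29.0 |
| 4.00 | 29.3 | 19.9 |

(scatter of a reading: 1 percentage point)

1. apparent order in G when 10% of the Z and L together are converted (percent change of the rate of making J for one percent more G charged)

- G is single-handed; Z and L are mirror images of each other, charged as a racemate, each of them at the stated concentration
- at the start none of X is dissolved
- steps under discussion: G -> E; X + G + L -> G + Q; D <-> X; X + G + Z -> G + J

Read the two tables against each other at 1.50 min. Thursday's log drop is 0.545, and Friday's, taken between its rows at 80.0 s and 120 s, is 0.386. Together with the charges, that gives the equal-time order 0.850, a reading that carries the scatter.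

We take the rate as proportional to [X][G][Z], so at equal conversion the order lies in [X][G]. If X is fed in proportion to what it lacks of saturation and eaten in proportion to live G, the equal-time order equals [X]/saturation, and that is the concentration we watch.

Reading down the columns, the slope of the log drop decays at 0.00683 s⁻¹ on Friday and 0.00652 s⁻¹ on Thursday, which we read as G being lost. More G reaches the mark sooner, with more of it alive. The mark counts Z and L together, and L is not read: Friday's Z has lost 9.2 percentage points by 40.0 s, and L can react as well, so as a guess we put the mark midway between the rows at 15.0 s and 40.0 s, at 27.5 s. Our order is then n(1 + decay × time × n) = 0.985.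

The forecast says 1.1, within 0.85 to 1.35, arguing “More G reaches that point sooner”.

The flask gives 0.87.

    G → E (k = 0.0120 s⁻¹)
    X + G + L → G + Q (k = 340 M⁻² s⁻¹)
    D ⇌ X, rate k3*(csat - [X]) (kL = 0.160 s⁻¹)
    X + G + Z → G + J (k = 1000 M⁻² s⁻¹)

That is below our 0.985. The mark falls at 0.495 min, and at 0.500 min [X] is 0.0201 M, a share 0.694 of saturation. With this share in place of 0.850, and k1 with that time, the rule gives 0.865. By 0.500 min J had reached 7.44% while G fell to 69.8% of its charge. By 2.50 min G stood at 16.5% with [X] at 0.0270 M, and by 5.00 min G was 2.73% with Z at 24.7%.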